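Micromolar-hours of enzyme are the unit I reckon in, and the first question is how many of them buy the first few percent.

the same everywhere: starting material 0.10 M
- autumn: second substrate 0.050 M; enzyme 97 µM; run made earlier
- noon: second substrate 0.050 M; enzyme 150 µM; run made earlier
- flask: second substrate 0.0500 M; enzyme 69 µM

| run | time / h | target / % |
|---|---|---|
| autumn | 0.250 | 6.9 |
| autumn | 0.667 | 21.7 |
| autumn | 1.33 | 39.3 |
| autumn | 2.00 | 51.1 |
| autumn | 3.00 | 63.7 |
| autumn | 4.00 | 70.7 |
| autumn | 5.00 | 74.4 |
| noon | 0.250 | 12.2 |
| noon | 0.667 | 32.1 |
| noon | 1.33 | 58.1 |
| noon | 2.00 | 73.0 |
| noon | 3.00 | 82.4 |
| noon | 4.00 | 87.5 |
| noon | 5.00 | 90.3 |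

(each reading ± 1 percentage point)

- what was read earlier has a scatter of 1 percentage point, one standard deviation
- no earlier run changes the charge of second substrate; that part of a forecast is a guess

- factor on the rate of making target when 5.0% of the starting material are converted if second substrate is charged twice over
- factor on the rate when 5.0% of the starting material are converted if enzyme is charged at 300 µM instead

I replace each early curve by its mean rate up to the first reading, scale that rate with c(enzyme), and average the autumn and noon runs, which gives 0.239 h for the flask: this is my five-percent time, the time to 5.0% conversion at the mean early rate per enzyme, scaled to the charge in hand. In one extreme the enzyme stays whole, so the rate goes with the charge and the factor for 300 µM is 4.35. But the noon run reaches the autumn run's 51.1% at about 1.15 h, on 0.890 of the autumn run's enzyme-hours, which I read as enzyme being lost (deactivation), and equating the mean enzyme-hours of the two runs gives a loss constant, as a reading, of 0.225 /h. In the other extreme the flask loses that enzyme for a whole five-percent time while the richer charge loses none, which gives 4.59. The richer charge loses a little over its shorter time, so I commit to 4.54, between the two. The noon run reads 0.0903 M of target at its last reading on a charge of 0.050 M of second substrate, so making target does not consume second substrate one to one, and my guess for doubling it is no change.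

The forecast gives 1.15 and 4.6, slightly above me on both, and holds that “the enzyme looks nearly saturated in starting material and probably also in second substrate”.

The simulation gives 0.900 and 4.53.

    starting material + enzyme ⇌ complex A (K = 21.0 /M, k = 89.5 /M/s)
    complex A → enzyme + target (k = 0.175 /s)
    second substrate + enzyme ⇌ complex B (K = 143 /M, k = 1750 /M/s)
    complex B → enzyme + second product (k = 1.69 /s)
    starting material + complex B → spent catalyst A (k = 4.03 × 10⁻⁴ /M/s)
    enzyme → spent catalyst B (k = 2.14 × 10⁻⁴ /s)

At the start of the flask, second substrate takes up enzyme into complex B ten times as fast as starting material takes it into complex A, forward steps alone, and by 0.800 h the flask holds 0% of its second substrate and 0.0500 M of second product. Against the five-percent time of 0.239 h, the flask reaches 5.0% at 0.294 h, 1.23 times as long, and the flask with the doubled charge of second substrate takes 0.414 h, which is 1.74 times the five-percent time.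

Readings and results stem from a simulated flask on assumed constants; noise was put on by code.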